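**Plan**

1. Retrosynthesis: remove the C3 angelate and the C6 acetate, read the C7 isopropyl as isopropenyl, and cut the ten-membered carbocycle at C6–C7 (homoallylic alcohol retron). This gives an open-chain 4,5-epoxy aldehyde with a terminal allylic chloride, which is cut at C2–C3 into geranyl chloride and ethyl (2E)-3-methyl-4-oxobut-2-enoate.
2. Enabling feature: in the ten-membered ring the oxygen-bearing C6 is adjacent to the isopropyl-bearing C7 and flanked by the C4–C5 oxirane, and the E-C1=C10 alkene and the trans-oxirane stiffen the tether. A C6 aldehyde can therefore be allylated by a C7/C11/C12 allylmetal, chelated by the oxirane oxygen, closing the ring and setting C6 and C7 at once.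
3. Forward order: C2–C3 by α-selective geranylbarium addition; the oxirane (first ring) on the open chain; the ten-membered carbocycle last, by Pd/Et2Zn umpolung allylation; then isopropenyl hydrogenation and the two esters.
4. Stereochemistry: C3 by CBS reduction (catalyst control); C4/C5 by Sharpless epoxidation (reagent control); C6 and C7 together in the ring closure, relayed from C5. Both E-alkenes come from the starting materials and the Z-angelate from angelic acid.

Key step: step 9

Remark: germacrane numbering is used for ring positions (C1=C10 alkene, C3 angelate, C4–C5 oxirane, C6 acetate, C7 isopropyl, C11–C13 side chain). CIP descriptors at C4/C5 change between intermediates only because substituent priorities change; the geometry is the same throughout.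

**Route**

Step 1
Reactants: 1 geranyl chloride; 2 ethyl (2E)-3-methyl-4-oxobut-2-enoate
Product: 4 ethyl (2E,6E)-4-hydroxy-3,7,11-trimethyldodeca-2,6,10-trienoate (racemic), via geranylbarium chloride 3 (not isolated)
Conditions: BaI2, lithium biphenylide, THF, rt (activated Ba); 1, −78 °C; then 2, −78 °C; aq. NH4Cl
Reagents that add atoms: none
Why: Carbonyl allylation with an allylbarium reagent, which should add through its α-carbon with retention of the E geometry and 1,2 to the aldehyde (far more electrophilic than the conjugated ester at −78 °C); the new carbinol C3 is racemic here and is corrected in steps 2 and 3.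

Step 2
Reactants: 4
Product: 5 ethyl (2E,6E)-3,7,11-trimethyl-4-oxododeca-2,6,10-trienoate
Conditions: Dess–Martin periodinane, NaHCO3, CH2Cl2, 0 °C
Reagents that add atoms: none
Why: Dess–Martin oxidation under buffered, non-basic conditions should give the ketone without moving the skipped alkene into conjugation.

Step 3
Reactants: 5
Product: 6 ethyl (2E,4S,6E)-4-hydroxy-3,7,11-trimethyldodeca-2,6,10-trienoate
Conditions: (R)-Me-CBS oxazaborolidine (cat.), catecholborane, toluene, −78 °C; then MeOH, aq. NaOH
Reagents that add atoms: none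
Why: Corey–Bakshi–Shibata reduction, in which the α-methyl alkenyl group acts as the large and the CH2 group as the small substituent, so the (R)-catalyst should deliver hydride 1,2 to the face that gives the (S)-carbinol (C3) and leave the ester alone.

Step 4
Reactants: 6
Product: 7 ethyl (2E,4S,6E)-4-[(tert-butyldimethylsilyl)oxy]-3,7,11-trimethyldodeca-2,6,10-trienoate
Conditions: TBSOTf, 2,6-lutidine, CH2Cl2, −78 to 0 °C
Reagents that add atoms: tert-butyldimethylsilyl triflate, CC(C)(C)[Si](C)(C)OS(=O)(=O)C(F)(F)F
Why: Silyl ether formation masks C3–OH so that only the primary hydroxyl made in step 5 directs the epoxidation; the stereocentre is not touched.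

Step 5
Reactants: 7
Product: 8 (2E,4S,6E)-4-[(tert-butyldimethylsilyl)oxy]-3,7,11-trimethyldodeca-2,6,10-trien-1-ol
Conditions: DIBAL-H, CH2Cl2, −78 °C; Rochelle salt
Reagents that add atoms: none
Why: DIBAL-H reduction of the enoate should give the E-allylic alcohol by clean 1,2-reduction, with the silyl ether and the isolated alkenes inert.

Step 6
Reactants: 8
Product: 9 [(2R,3S)-3-{(1S,3E)-1-[(tert-butyldimethylsilyl)oxy]-4,8-dimethylnona-3,7-dien-1-yl}-3-methyloxiran-2-yl]methanol
Conditions: Ti(OiPr)4 (cat.), D-(−)-diisopropyl tartrate (cat.), t-BuOOH, 4 Å MS, CH2Cl2, −20 °C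
Reagents that add atoms: tert-butyl hydroperoxide, CC(C)(C)OO
Why: Sharpless asymmetric epoxidation, in which the D-(−)-tartrate titanium complex should deliver oxygen to one face of the E-trisubstituted allylic alcohol under reagent control (overriding the C3 silyloxy centre) and so set C4 and C5 as the trans-oxirane, while the two alkenes without an allylic hydroxyl stay untouched.

Step 7
Reactants: 9
Product: 10 [(2R,3S)-3-{(1S,3E)-1-[(tert-butyldimethylsilyl)oxy]-7-chloro-4,8-dimethylnona-3,8-dien-1-yl}-3-methyloxiran-2-yl]methanol (both epimers at the CHCl carbon)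
Conditions: NaOCl (aq.), CeCl3·7H2O, CH2Cl2/H2O, 0 °C
Reagents that add atoms: sodium hypochlorite, [Na+].[O-]Cl
Why: Ene-type allylic chlorination by hypochlorous acid (Cl+ addition, proton loss from a methyl group with double-bond shift) should occur at the terminal trisubstituted alkene, the most electron-rich and least hindered one, because the C1=C10 alkene is deactivated and shielded by the neighbouring silyloxy/oxirane unit; the new C–Cl centre is formed without control and is erased in step 9.

Step 8
Reactants: 10
Product: 11 (2S,3S)-3-{(1S,3E)-1-[(tert-butyldimethylsilyl)oxy]-7-chloro-4,8-dimethylnona-3,8-dien-1-yl}-3-methyloxirane-2-carbaldehyde (both epimers at the CHCl carbon)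
Conditions: Dess–Martin periodinane, NaHCO3, CH2Cl2, 0 °C; used crude
Reagents that add atoms: none
Why: Buffered Dess–Martin oxidation should give the sensitive α,β-epoxy aldehyde without epimerisation at C5 or loss of the allylic chloride.

Step 9
Reactants: 11
Product: 13 (3S,4S,5R,6S,7R,1(10)E)-3-[(tert-butyldimethylsilyl)oxy]-4,5-epoxygermacra-1(10),11-dien-6-ol, via allylzinc reagent 12 (not isolated)
Conditions: Pd(PPh3)4 (cat.), Et2Zn (excess), THF, rt, slow addition of 11 to high dilution; aq. NH4Cl
Reagents that add atoms: none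
Why: Pd(0) ionises the allylic chloride of 11 (both CHCl epimers converge) to a 2-methyl-η3-allyl complex, allyl-for-ethyl exchange with Et2Zn gives the σ-allylzinc 12 with zinc on the primary carbon C12, and its γ-carbon C7 adds to the aldehyde carbon C6 through a closed six-membered chair (Zimmerman–Traxler-type) transition state. The closest known reaction type is the Pd-catalysed, Et2Zn-mediated umpolung allylation of aldehydes with allylic halides or esters, which is also known in intramolecular form for medium rings. The ten-membered carbocycle closes by a 10-exo-trig attack on the carbonyl (SE2′ at the allyl unit), which leaves C11=C12 outside the ring as the isopropenyl group. C6 is controlled by the C5 stereocentre of the Sharpless-derived oxirane: zinc is expected to bridge the carbonyl and oxirane oxygens, so that C7 attacks the aldehyde face away from C4 and gives the 5,6-syn carbinol (6S, the chelation product). C7 is controlled relative to C6 by the fused chair: the tether C5–C4–C3–C2–C1=C10–C9–C8, stiffened by the trans-oxirane and the E-alkene, should span C6 and C7 most easily with C8 axial (Z-allylzinc, reached by fast 1,3-metallotropy), which places C6–OH and the isopropenyl group cis on the ring (7R). The step needs γ- over α-attack (ten- versus twelve-membered ring), cyclisation over oligomerisation and allyl over ethyl transfer; these are secured by the cyclic SE2′ transition state of the primary allylzinc, by slow addition at high dilution and by the inertness of Et2Zn towards aldehydes without a catalyst for alkyl transfer.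

Step 10
Reactants: 13
Product: 14 (3S,4S,5R,6S,7R,1(10)E)-3-[(tert-butyldimethylsilyl)oxy]-4,5-epoxygermacr-1(10)-en-6-ol
Conditions: H2 (1 atm), RhCl(PPh3)3 (cat.), benzene, rt
Reagents that add atoms: none
Why: Homogeneous hydrogenation with Wilkinson's catalyst should reduce the 1,1-disubstituted isopropenyl alkene much faster than the trisubstituted ring alkene, under neutral conditions that spare the oxirane and touch no stereocentre.

Step 11
Reactants: 14
Product: 15 (3S,4S,5R,6S,7R,1(10)E)-3-[(tert-butyldimethylsilyl)oxy]-4,5-epoxygermacr-1(10)-en-6-yl acetate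
Conditions: Ac2O, Et3N, DMAP (cat.), CH2Cl2, 0 °C to rt
Reagents that add atoms: acetic anhydride, CC(=O)OC(C)=O
Why: DMAP-catalysed acylation of the only free hydroxyl (C6) under basic conditions, which the acid-sensitive epoxy-germacrene tolerates, with retention at C6.

Step 12
Reactants: 15
Product: 16 (3S,4R,5R,6S,7R,1(10)E)-3-hydroxy-4,5-epoxygermacr-1(10)-en-6-yl acetate
Conditions: TBAF, AcOH (1:1), THF, 0 °C to rt
Reagents that add atoms: none
Why: Fluoride desilylation buffered with acetic acid should free C3–OH without acid (no transannular oxirane opening) and without a free alkoxide (no Payne rearrangement or acetate loss).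

Step 13
Reactants: 16; 17 angelic acid [(2Z)-2-methylbut-2-enoic acid]
Product: 19 (3S,4R,5R,6S,7R,1(10)E)-6-acetoxy-4,5-epoxygermacr-1(10)-en-3-yl (2Z)-2-methylbut-2-enoate (target), via angelic 2,4,6-trichlorobenzoic anhydride 18 (not isolated)
Conditions: 17, 2,4,6-trichlorobenzoyl chloride, Et3N, toluene, rt; then 16, 75 °C
Reagents that add atoms: none
Why: Yamaguchi esterification through the mixed anhydride, run without a nucleophilic catalyst, should acylate the hindered C3–OH with retention and keep the Z geometry of the angelate (no isomerisation to tiglate); the epoxy-germacrene has no 1,5-diene and should tolerate the temperature.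

**Compound list**

1 | geranyl chloride [(2E)-1-chloro-3,7-dimethylocta-2,6-diene] | CC(C)=CCC/C(C)=C/CCl | starting material
2 | ethyl (2E)-3-methyl-4-oxobut-2-enoate | CCOC(=O)/C=C(\C)C=O | starting material
3 | geranylbarium chloride (not isolated) | CC(C)=CCC/C(C)=C/C[Ba]Cl | intermediate
4 | ethyl (2E,6E)-4-hydroxy-3,7,11-trimethyldodeca-2,6,10-trienoate (racemic) | CCOC(=O)/C=C(\C)C(O)C/C=C(\C)CCC=C(C)C | intermediate
5 | ethyl (2E,6E)-3,7,11-trimethyl-4-oxododeca-2,6,10-trienoate | CCOC(=O)/C=C(\C)C(=O)C/C=C(\C)CCC=C(C)C | intermediate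
6 | ethyl (2E,4S,6E)-4-hydroxy-3,7,11-trimethyldodeca-2,6,10-trienoate | CCOC(=O)/C=C(\C)[C@@H](O)C/C=C(\C)CCC=C(C)C | intermediate
7 | ethyl (2E,4S,6E)-4-[(tert-butyldimethylsilyl)oxy]-3,7,11-trimethyldodeca-2,6,10-trienoate | CCOC(=O)/C=C(\C)[C@@H](O[Si](C)(C)C(C)(C)C)C/C=C(\C)CCC=C(C)C | intermediate
8 | (2E,4S,6E)-4-[(tert-butyldimethylsilyl)oxy]-3,7,11-trimethyldodeca-2,6,10-trien-1-ol | OC/C=C(\C)[C@@H](O[Si](C)(C)C(C)(C)C)C/C=C(\C)CCC=C(C)C | intermediate
9 | [(2R,3S)-3-{(1S,3E)-1-[(tert-butyldimethylsilyl)oxy]-4,8-dimethylnona-3,7-dien-1-yl}-3-methyloxiran-2-yl]methanol | OC[C@H]1O[C@]1(C)[C@@H](O[Si](C)(C)C(C)(C)C)C/C=C(\C)CCC=C(C)C | intermediate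
10 | [(2R,3S)-3-{(1S,3E)-1-[(tert-butyldimethylsilyl)oxy]-7-chloro-4,8-dimethylnona-3,8-dien-1-yl}-3-methyloxiran-2-yl]methanol (both epimers at the CHCl carbon) | OC[C@H]1O[C@]1(C)[C@@H](O[Si](C)(C)C(C)(C)C)C/C=C(\C)CCC(Cl)C(C)=C | intermediate
11 | (2S,3S)-3-{(1S,3E)-1-[(tert-butyldimethylsilyl)oxy]-7-chloro-4,8-dimethylnona-3,8-dien-1-yl}-3-methyloxirane-2-carbaldehyde (both epimers at the CHCl carbon) | O=C[C@H]1O[C@]1(C)[C@@H](O[Si](C)(C)C(C)(C)C)C/C=C(\C)CCC(Cl)C(C)=C | intermediate
12 | ethyl(allyl)zinc reagent from 11, zinc on the primary allyl carbon C12 (not isolated) | O=C[C@H]1O[C@]1(C)[C@@H](O[Si](C)(C)C(C)(C)C)C/C=C(\C)CCC=C(C)C[Zn]CC | intermediate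
13 | (3S,4S,5R,6S,7R,1(10)E)-3-[(tert-butyldimethylsilyl)oxy]-4,5-epoxygermacra-1(10),11-dien-6-ol | CC(C)(C)[Si](C)(C)O[C@H]1C/C=C(\C)CC[C@H](C(C)=C)[C@H](O)[C@H]2O[C@]12C | intermediate
14 | (3S,4S,5R,6S,7R,1(10)E)-3-[(tert-butyldimethylsilyl)oxy]-4,5-epoxygermacr-1(10)-en-6-ol | CC(C)(C)[Si](C)(C)O[C@H]1C/C=C(\C)CC[C@H](C(C)C)[C@H](O)[C@H]2O[C@]12C | intermediate
15 | (3S,4S,5R,6S,7R,1(10)E)-3-[(tert-butyldimethylsilyl)oxy]-4,5-epoxygermacr-1(10)-en-6-yl acetate | CC(C)(C)[Si](C)(C)O[C@H]1C/C=C(\C)CC[C@H](C(C)C)[C@H](OC(C)=O)[C@H]2O[C@]12C | intermediate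
16 | (3S,4R,5R,6S,7R,1(10)E)-3-hydroxy-4,5-epoxygermacr-1(10)-en-6-yl acetate | O[C@H]1C/C=C(\C)CC[C@H](C(C)C)[C@H](OC(C)=O)[C@H]2O[C@]12C | intermediate
17 | angelic acid [(2Z)-2-methylbut-2-enoic acid] | C/C=C(/C)C(=O)O | starting material
18 | angelic 2,4,6-trichlorobenzoic anhydride (not isolated) | C/C=C(/C)C(=O)OC(=O)c1c(Cl)cc(Cl)cc1Cl | intermediate
19 | (3S,4R,5R,6S,7R,1(10)E)-6-acetoxy-4,5-epoxygermacr-1(10)-en-3-yl (2Z)-2-methylbut-2-enoate; systematically [(1R,2S,4E,8R,9S,10R)-9-acetoxy-1,5-dimethyl-8-(propan-2-yl)-11-oxabicyclo[8.1.0]undec-4-en-2-yl] (2Z)-2-methylbut-2-enoate | C/C=C(/C)C(=O)O[C@H]1C/C=C(\C)CC[C@H](C(C)C)[C@H](OC(C)=O)[C@H]2O[C@]12C | target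

**Step count and risks**

Total step count: 13. Longest linear sequence: 13 steps (1 or 2 to 19).

Steps most likely to fail:

Step 9. The allylzinc may add through a non-chelated, Felkin-type array or through the diequatorial chair, so that facial selectivity at the aldehyde is lost; intermolecular allylation and ethyl transfer may also compete. This fallback only corrects C6; if C7 comes out wrong relative to the oxirane, it does not help. In the fallback C6 is set by a separate ketone reduction instead of in the ring closure. Setting out from 11, the ring is closed as in step 9 or with CrCl2 and catalytic LiI in THF (Nozaki–Hiyama–Kishi-type allylation, which does not rely on chelation) to the C6-epimeric carbinol (3S,4S,5R,6R,7R,1(10)E)-3-[(tert-butyldimethylsilyl)oxy]-4,5-epoxygermacra-1(10),11-dien-6-ol F1. Buffered Dess–Martin oxidation gives the epoxy ketone (3S,4S,5S,7R,1(10)E)-3-[(tert-butyldimethylsilyl)oxy]-4,5-epoxygermacra-1(10),11-dien-6-one F2. Reduction with L-Selectride in THF at −78 °C, where the bulky non-chelating hydride should enter anti to the oxirane C–O bond (Felkin–Anh) and from the ring periphery, should give the 5,6-syn carbinol 13, where the route is rejoined.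

Step 7. Site selectivity between the terminal and the C1=C10 alkene may be poor, and chlorohydrin formation or oxirane opening in the Lewis-acidic aqueous medium may intervene. The fallback replaces the ene-chlorination by allylic hydroxylation and chlorination of the resulting alcohol. Setting out from 9, SeO2 (cat.)/t-BuOOH in CH2Cl2 at 0 °C oxidises the terminal (E)-methyl group, the usual site in farnesyl-type chains, to the diol [(2R,3S)-3-{(1S,3E,7E)-1-[(tert-butyldimethylsilyl)oxy]-9-hydroxy-4,8-dimethylnona-3,7-dien-1-yl}-3-methyloxiran-2-yl]methanol F3. NCS/Me2S without base (Corey–Kim conditions), which convert only allylic hydroxyls into chlorides, gives the primary allylic chloride [(2R,3S)-3-{(1S,3E,7E)-1-[(tert-butyldimethylsilyl)oxy]-9-chloro-4,8-dimethylnona-3,7-dien-1-yl}-3-methyloxiran-2-yl]methanol F4. Buffered Dess–Martin oxidation gives the aldehyde (2S,3S)-3-{(1S,3E,7E)-1-[(tert-butyldimethylsilyl)oxy]-9-chloro-4,8-dimethylnona-3,7-dien-1-yl}-3-methyloxirane-2-carbaldehyde F5. Under the conditions of step 9, F5 ionises to the same η3-allyl complex and hence the same allylzinc 12, and the route is rejoined at 13.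

Step 3. Enantioface discrimination may be insufficient, and conjugate reduction or migration of the skipped alkene may occur in the sensitive 4-oxo-2-enoate 5. The fallback drops the ketone and resolves through the reagent-controlled epoxidation. Setting out from racemic 4, silylation as in step 4 gives racemic ethyl (2E,6E)-4-[(tert-butyldimethylsilyl)oxy]-3,7,11-trimethyldodeca-2,6,10-trienoate F6, and DIBAL-H reduction as in step 5 gives racemic (2E,6E)-4-[(tert-butyldimethylsilyl)oxy]-3,7,11-trimethyldodeca-2,6,10-trien-1-ol F7. Sharpless epoxidation with D-(−)-diisopropyl tartrate, run to full conversion, should turn the two enantiomers into two diastereomers of fixed oxirane configuration: 9 and its side-chain epimer [(2R,3S)-3-{(1R,3E)-1-[(tert-butyldimethylsilyl)oxy]-4,8-dimethylnona-3,7-dien-1-yl}-3-methyloxiran-2-yl]methanol F8. Chromatographic separation rejoins the route at 9, at the cost of half the material.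

Further compounds
F1 | step 9 | (3S,4S,5R,6R,7R,1(10)E)-3-[(tert-butyldimethylsilyl)oxy]-4,5-epoxygermacra-1(10),11-dien-6-ol | CC(C)(C)[Si](C)(C)O[C@H]1C/C=C(\C)CC[C@H](C(C)=C)[C@@H](O)[C@H]2O[C@]12C
F2 | step 9 | (3S,4S,5S,7R,1(10)E)-3-[(tert-butyldimethylsilyl)oxy]-4,5-epoxygermacra-1(10),11-dien-6-one | CC(C)(C)[Si](C)(C)O[C@H]1C/C=C(\C)CC[C@H](C(C)=C)C(=O)[C@H]2O[C@]12C
F3 | step 7 | [(2R,3S)-3-{(1S,3E,7E)-1-[(tert-butyldimethylsilyl)oxy]-9-hydroxy-4,8-dimethylnona-3,7-dien-1-yl}-3-methyloxiran-2-yl]methanol | OC[C@H]1O[C@]1(C)[C@@H](O[Si](C)(C)C(C)(C)C)C/C=C(\C)CC/C=C(\C)CO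
F4 | step 7 | [(2R,3S)-3-{(1S,3E,7E)-1-[(tert-butyldimethylsilyl)oxy]-9-chloro-4,8-dimethylnona-3,7-dien-1-yl}-3-methyloxiran-2-yl]methanol | OC[C@H]1O[C@]1(C)[C@@H](O[Si](C)(C)C(C)(C)C)C/C=C(\C)CC/C=C(\C)CCl
F5 | step 7 | (2S,3S)-3-{(1S,3E,7E)-1-[(tert-butyldimethylsilyl)oxy]-9-chloro-4,8-dimethylnona-3,7-dien-1-yl}-3-methyloxirane-2-carbaldehyde | O=C[C@H]1O[C@]1(C)[C@@H](O[Si](C)(C)C(C)(C)C)C/C=C(\C)CC/C=C(\C)CCl
F6 | step 3 | ethyl (2E,6E)-4-[(tert-butyldimethylsilyl)oxy]-3,7,11-trimethyldodeca-2,6,10-trienoate (racemic) | CCOC(=O)/C=C(\C)C(O[Si](C)(C)C(C)(C)C)C/C=C(\C)CCC=C(C)C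
F7 | step 3 | (2E,6E)-4-[(tert-butyldimethylsilyl)oxy]-3,7,11-trimethyldodeca-2,6,10-trien-1-ol (racemic) | OC/C=C(\C)C(O[Si](C)(C)C(C)(C)C)C/C=C(\C)CCC=C(C)C
F8 | step 3 | [(2R,3S)-3-{(1R,3E)-1-[(tert-butyldimethylsilyl)oxy]-4,8-dimethylnona-3,7-dien-1-yl}-3-methyloxiran-2-yl]methanol | OC[C@H]1O[C@]1(C)[C@H](O[Si](C)(C)C(C)(C)C)C/C=C(\C)CCC=C(C)C
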